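The numbers in the tables are simulated on assumed constants, and the scatter is random.

Work in minutes and in fractions of the charge, and follow the reciprocal of the fraction of electrophile left. If the loss runs on two partners that keep a fixed ratio to each other as they fall, this reciprocal climbs in a straight line, and the slope goes with the charge of electrophile. That slope is an apparent second-order rate.

| setting | amber | red | epsilon | gamma |
|---|---|---|---|---|
| electrophile | 0.020 M (fed, over 1.0 min) | 0.020 M (fed, over 1.0 min) | 0.020 M (fed, over 1.0 min) | 0.020 M (fed, over 1.0 min) |
| nucleophile | 3 equiv | 3 equiv | 3.00 equiv | 3.00 equiv |
| free base | 2.3 equiv | 2.5 equiv | 3.00 equiv | 3.90 equiv |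
| remark | run made earlier; the fed solution adds 0.50 times the starting volume | run made earlier; the fed solution adds 0.50 times the starting volume | the fed solution adds 0.50 times the starting volume | the fed solution adds 0.50 times the starting volume |
| time |  |  | 10 min | 10 min |

| run | time / min | electrophile / % | target / % |
|---|---|---|---|
| amber | 1.33 | 58.5 | 40.7 |
| amber | 2.50 | 37.0 | 57.5 |
| amber | 4.00 | 25.3 | 67.6 |
| amber | 5.00 | 21.4 | 71.5 |
| red | 0.667 | 49.5 | 19.5 |
| red | 2.00 | 44.6 | 52.8 |
| red | 3.00 | 33.1 | 62.8 |
| red | 5.00 | 22.0 | 71.0 |

(each reading ± 1 percentage point)

- charges are per starting volume, the dose included; the dosed solution carries all of it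
- percentages count the whole charge, also what has not yet gone in

- part of the electrophile that has reacted at the end, epsilon
- part of the electrophile that has reacted at the end, gamma
- what raising the equivalents of free base from its lowest to its highest value here does to the part of the electrophile that has reacted (changes below 5 percentage points count as none) (it falls / no change / it rises)

Begin on the first rung, the feed of 1.0 min. In red at 0.667 min, electrophile and target add up to 69.0% with 66.7% fed, so the readings stand for what has gone in, as a share of the whole charge. On the next rung, just after the feed, amber falls from 58.5% to 37.0% in 1.17 min.

Then the fall slows. Between 2.50 min and 5.00 min, amber gives the climb per minute of the reciprocal, 0.788 /min, a reading that carries the scatter.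

My own reckoning carries the climb forward and leaves 11.6%, so 88.4% has reacted. Amber and red differ by 0.6 percentage points at 5.00 min, less than the scatter. I therefore give gamma the same figure and expect no change, though that span of base is narrow.

The forecast gives 88% (83% to 95%) for epsilon, 89% (82% to 98%) for gamma, and no change, adding: “Base dependence is poorly constrained, since the tested range is narrow”.

The flasks give 90.6% for epsilon and 91.0% for gamma, a change of 0.46 points, so no change; the forecast holds.

    electrophile + target → side product (k = 0.0530 /M/s)
    2 nucleophile → homo dimer (k = 0.130 /M/s)
    nucleophile + acid set free ⇌ protonated nucleophile, settled at all times (K = 79000 /M)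
    electrophile + nucleophile → acid set free + target (k = 0.510 /M/s)
    acid set free + free base ⇌ salt of the base, settled at all times (K = 22000 /M)

Moving epsilon's answer by 5 points takes nucleophile down to 2.19 equiv, or up to 5.17 equiv. From 1.00 min to 10 min, epsilon's climb was 1.02 /min, steeper than the 0.788 /min read from amber. Now take the neighbouring flask, with 0.012 M of electrophile and the equivalents held. Scaled by charge, the climb becomes 0.611 /min. Starting from epsilon's 68.6% at the end of the feed, that leaves 14.4%, and the neighbouring flask holds 14% at 10 min.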